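The route rests on disconnecting the O1–C8a aryl ether bond of the dihydropyran ring, the bond between arene carbon C8a and the oxygen on the fully substituted carbinol carbon C2. Since C2 bears no hydrogen and its C–O bond is never broken, a palladium-catalysed intramolecular aryl etherification closes the chroman in one operation while the (R) configuration, taken from (R)-linalool, passes through unchanged. The cyclisation precursor is an open-chain tertiary alcohol carrying the finished (2E,6E)-dienoate chain and, two carbons away, an aryl bromide flanked by the C8 methyl group, its phenol masked as a triisopropylsilyl ether.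

Key step: step 10

Assumption: (R)-(−)-linalool of high enantiomeric purity is used, because the route transfers its configuration but cannot raise the ee; the phenol is carried as a triisopropylsilyl ether, not a methyl ether, so that the last step needs only fluoride and hydroxide and no hot thiolate next to the enoate.

Step 1
Reactants: 1 (R)-linalool
Product: 3 (2E,6R)-2,6-dimethylocta-2,7-diene-1,6-diol, via hydroxy enal 2 (not isolated)
Conditions: SeO2 (0.3 equiv), tBuOOH (2.5 equiv), salicylic acid (0.1 equiv), CH2Cl2, 0 °C to rt; aq. Na2SO3 wash; then NaBH4, MeOH, 0 °C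
Reagents that add atoms: selenium dioxide, O=[Se]=O; tert-butyl hydroperoxide, CC(C)(C)OO
Why: Riley-type allylic oxidation run catalytically in SeO2 (ene reaction, then [2,3]-sigmatropic shift) should attack only the trisubstituted alkene at its (E)-methyl group, since the vinyl group has no allylic hydrogen, and the NaBH4 stage should return any over-oxidised enal to the allylic alcohol by 1,2-reduction, the carbinol centre staying untouched.

Step 2
Reactants: 3 (2E,6R)-2,6-dimethylocta-2,7-diene-1,6-diol
Product: 4 (3R,6E)-8-bromo-3,7-dimethylocta-1,6-dien-3-ol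
Conditions: CBr4 (1.15 equiv), PPh3 (1.2 equiv), CH2Cl2, −30 to 0 °C; short silica pad, used at once
Reagents that add atoms: carbon tetrabromide, BrC(Br)(Br)Br
Why: In this Appel reaction the primary allylic alkoxyphosphonium ion should be displaced by bromide in an SN2 step at low temperature with retention of the (E)-alkene, while the hindered tertiary alcohol should not be activated by the near-stoichiometric reagent.

Step 3
Reactants: 4 (3R,6E)-8-bromo-3,7-dimethylocta-1,6-dien-3-ol
Product: 5 ethyl (4E,8R)-8-hydroxy-4,8-dimethyldeca-4,9-dienoate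
Conditions: LiN(iPr)2 (3.2 equiv), EtOAc (3.3 equiv), THF, −78 °C; DMPU; then 4, −78 to −40 °C; aq. NH4Cl
Reagents that add atoms: ethyl acetate, CCOC(C)=O
Why: This is an ester enolate alkylation (SN2 at the primary allylic carbon) in which the first equivalent of enolate only deprotonates the tertiary alcohol, whose hindered lithium alkoxide is a poor nucleophile at −78 °C, and the excess enolate should form the C–C bond.

Step 4
Reactants: 5 ethyl (4E,8R)-8-hydroxy-4,8-dimethyldeca-4,9-dienoate
Product: 6 (4E,8R)-8-hydroxy-4,8-dimethyldeca-4,9-dienal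
Conditions: iBu2AlH (2.1 equiv), CH2Cl2, −78 °C; MeOH at −78 °C, then aq. potassium sodium tartrate
Reagents that add atoms: none
Why: In this partial ester reduction the first equivalent of iBu2AlH is consumed by the alcohol and the second should give a tetrahedral aluminium hemiacetal that is stable at −78 °C and releases the aldehyde only on work-up, the alkenes being inert to the hydride.

Step 5
Reactants: 6 (4E,8R)-8-hydroxy-4,8-dimethyldeca-4,9-dienal; 7 methyl 2-(triphenylphosphoranylidene)propanoate
Product: 8 methyl (2E,6E,10R)-10-hydroxy-2,6,10-trimethyldodeca-2,6,11-trienoate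
Conditions: 7 (1.3 equiv), CH2Cl2, rt to 40 °C
Reagents that add atoms: none
Why: Wittig olefination with a stabilised α-methyl ylide should give the (E)-trisubstituted enoate through reversible, thermodynamically controlled oxaphosphetane formation, and the free tertiary alcohol and the other alkenes do not interfere.

Step 6
Reactants: 9 4-amino-3-methylphenol
Product: 10 2-methyl-4-[(triisopropylsilyl)oxy]aniline
Conditions: TIPSCl (1.1 equiv), imidazole (2.2 equiv), DMF, 0 °C to rt
Reagents that add atoms: triisopropylsilyl chloride, CC(C)[Si](Cl)(C(C)C)C(C)C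
Why: Silyl ether formation with a bulky silyl chloride and imidazole should be selective for the phenol oxygen, any N-silylated material being hydrolysed on aqueous work-up.

Step 7
Reactants: 10 2-methyl-4-[(triisopropylsilyl)oxy]aniline
Product: 11 2-iodo-6-methyl-4-[(triisopropylsilyl)oxy]aniline
Conditions: BnMe3N+ ICl2− (1.05 equiv), CaCO3 (1.5 equiv), CH2Cl2/MeOH 2:1, rt, dark
Reagents that add atoms: benzyltrimethylammonium dichloroiodate, C[N+](C)(C)Cc1ccccc1.Cl[I-]Cl
Why: Electrophilic aromatic iodination should be directed by the amino group to its only free ortho position (para carries the silyloxy group, the other ortho position the methyl group), and CaCO3 buffers the HCl so that the silyl ether survives.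

Step 8
Reactants: 11 2-iodo-6-methyl-4-[(triisopropylsilyl)oxy]aniline
Product: 13 (4-bromo-3-iodo-5-methylphenoxy)triisopropylsilane, via arenediazonium bromide 12 (not isolated)
Conditions: tBuONO (1.5 equiv), CuBr2 (1.2 equiv), MeCN, 0 to 60 °C
Reagents that add atoms: copper dibromide, [Cu+2].[Br-].[Br-]
Why: Non-aqueous Sandmeyer bromination (diazotisation by the alkyl nitrite, then copper-mediated replacement of N2 by bromide) should place bromine between the methyl group and iodine without the aqueous acid that could cleave the silyl ether.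

Step 9
Reactants: 8 methyl (2E,6E,10R)-10-hydroxy-2,6,10-trimethyldodeca-2,6,11-trienoate; 13 (4-bromo-3-iodo-5-methylphenoxy)triisopropylsilane
Product: 15 methyl (2E,6E,10R)-12-{2-bromo-3-methyl-5-[(triisopropylsilyl)oxy]phenyl}-10-hydroxy-2,6,10-trimethyldodeca-2,6-dienoate, via B-alkyl-9-BBN adduct 14 (not isolated)
Conditions: 9-BBN (1.6 equiv), THF, 0 °C to rt; then aq. K3PO4 (3 M), 13 (1.0 equiv), PdCl2(dppf) (5 mol %), DMF, rt to 40 °C
Reagents that add atoms: none
Why: 9-BBN should hydroborate only the monosubstituted vinyl group (boron on the terminal carbon) in preference to the two trisubstituted alkenes and the ester, and the B-alkyl Suzuki–Miyaura coupling should then occur at the C–I bond, whose oxidative addition is far faster than that of the hindered, electron-rich C–Br bond, the carbinol centre taking no part.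

Step 10
Reactants: 15 methyl (2E,6E,10R)-12-{2-bromo-3-methyl-5-[(triisopropylsilyl)oxy]phenyl}-10-hydroxy-2,6,10-trimethyldodeca-2,6-dienoate
Product: 16 methyl (2E,6E)-9-{(2R)-2,8-dimethyl-6-[(triisopropylsilyl)oxy]-3,4-dihydro-2H-chromen-2-yl}-2,6-dimethylnona-2,6-dienoate
Conditions: Pd(OAc)2 (5 mol %), rac-2-(di-tert-butylphosphino)-1,1'-binaphthyl (6 mol %), Cs2CO3 (1.5 equiv), toluene, 80 °C, argon
Reagents that add atoms: none
Why: Pd(OAc)2 is reduced in the flask to a zerovalent palladium–phosphine complex that inserts into the C8a–Br bond; Cs2CO3 then deprotonates the bound tertiary alcohol to give a seven-membered aryl(alkoxo) divalent palladium chelate, and C–O reductive elimination, promoted by the bulky electron-rich phosphine, should form O1–C8a and regenerate the catalyst. The closest known reaction type is the Buchwald–Hartwig-type palladium-catalysed intramolecular etherification of aryl bromides with tertiary alcohols to 2,2-disubstituted chromans. The dihydropyran ring closes as a six-membered ring by aryl C–O bond formation out of the seven-membered palladacycle, not by attack on C2. No stereocentre is created: only the aryl C–Br bond reacts and the C2–O bond stays intact, so C2 keeps the (R) configuration of linalool. The step needs C–O coupling to win over β-hydride elimination, Heck and hydrodebromination pathways: the tertiary alkoxide has no carbinol hydrogen, the nearest alkene is too remote for carbopalladation, the single C–Br bond is the only site for oxidative addition, and the ester and silyl ether tolerate Cs2CO3 in dry toluene.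

Step 11
Reactants: 16 methyl (2E,6E)-9-{(2R)-2,8-dimethyl-6-[(triisopropylsilyl)oxy]-3,4-dihydro-2H-chromen-2-yl}-2,6-dimethylnona-2,6-dienoate
Product: 18 (2E,6E)-9-[(2R)-6-hydroxy-2,8-dimethyl-3,4-dihydro-2H-chromen-2-yl]-2,6-dimethylnona-2,6-dienoic acid (CNP0176653.1), via phenol methyl ester 17 (not isolated)
Conditions: Bu4NF (1.2 equiv), THF, 0 °C; then LiOH (6 equiv), THF/MeOH/H2O, rt to 40 °C, argon, degassed; 1 M HCl to pH 3 at 0 °C
Reagents that add atoms: lithium hydroxide, [Li+].[OH-]
Why: Fluoride-induced cleavage of the aryl silyl ether followed by saponification of the methyl enoate should free both functions under mild conditions that leave the alkenes and the C2 stereocentre untouched, exclusion of air protecting the electron-rich phenolate.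

Compound list
1 | (R)-linalool, (3R)-3,7-dimethylocta-1,6-dien-3-ol | C=C[C@](C)(O)CCC=C(C)C | starting material
2 | (2E,6R)-6-hydroxy-2,6-dimethylocta-2,7-dienal | C=C[C@](C)(O)CC/C=C(\C)C=O | intermediate (not isolated)
3 | (2E,6R)-2,6-dimethylocta-2,7-diene-1,6-diol | C=C[C@](C)(O)CC/C=C(\C)CO | intermediate
4 | (3R,6E)-8-bromo-3,7-dimethylocta-1,6-dien-3-ol | C=C[C@](C)(O)CC/C=C(\C)CBr | intermediate
5 | ethyl (4E,8R)-8-hydroxy-4,8-dimethyldeca-4,9-dienoate | C=C[C@](C)(O)CC/C=C(\C)CCC(=O)OCC | intermediate
6 | (4E,8R)-8-hydroxy-4,8-dimethyldeca-4,9-dienal | C=C[C@](C)(O)CC/C=C(\C)CCC=O | intermediate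
7 | methyl 2-(triphenylphosphoranylidene)propanoate | COC(=O)C(C)=P(c1ccccc1)(c1ccccc1)c1ccccc1 | starting material
8 | methyl (2E,6E,10R)-10-hydroxy-2,6,10-trimethyldodeca-2,6,11-trienoate | C=C[C@](C)(O)CC/C=C(\C)CC/C=C(\C)C(=O)OC | intermediate
9 | 4-amino-3-methylphenol | Cc1cc(O)ccc1N | starting material
10 | 2-methyl-4-[(triisopropylsilyl)oxy]aniline | Cc1cc(O[Si](C(C)C)(C(C)C)C(C)C)ccc1N | intermediate
11 | 2-iodo-6-methyl-4-[(triisopropylsilyl)oxy]aniline | Cc1cc(O[Si](C(C)C)(C(C)C)C(C)C)cc(I)c1N | intermediate
12 | 2-iodo-6-methyl-4-[(triisopropylsilyl)oxy]benzenediazonium bromide | Cc1cc(O[Si](C(C)C)(C(C)C)C(C)C)cc(I)c1[N+]#N.[Br-] | intermediate (not isolated)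
13 | (4-bromo-3-iodo-5-methylphenoxy)triisopropylsilane | Cc1cc(O[Si](C(C)C)(C(C)C)C(C)C)cc(I)c1Br | intermediate
14 | methyl (2E,6E,10S)-12-(9-borabicyclo[3.3.1]nonan-9-yl)-10-hydroxy-2,6,10-trimethyldodeca-2,6-dienoate (same spatial arrangement as 8; the descriptor changes only because the boron-bearing branch ranks lower) | C/C(=C\CC[C@@](C)(O)CCB1C2CCCC1CCC2)CC/C=C(\C)C(=O)OC | intermediate (not isolated)
15 | methyl (2E,6E,10R)-12-{2-bromo-3-methyl-5-[(triisopropylsilyl)oxy]phenyl}-10-hydroxy-2,6,10-trimethyldodeca-2,6-dienoate | C/C(=C\CC[C@@](C)(O)CCc1cc(O[Si](C(C)C)(C(C)C)C(C)C)cc(C)c1Br)CC/C=C(\C)C(=O)OC | intermediate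
16 | methyl (2E,6E)-9-{(2R)-2,8-dimethyl-6-[(triisopropylsilyl)oxy]-3,4-dihydro-2H-chromen-2-yl}-2,6-dimethylnona-2,6-dienoate | C/C(=C\CC[C@]1(C)CCc2cc(O[Si](C(C)C)(C(C)C)C(C)C)cc(C)c2O1)CC/C=C(\C)C(=O)OC | intermediate
17 | methyl (2E,6E)-9-[(2R)-6-hydroxy-2,8-dimethyl-3,4-dihydro-2H-chromen-2-yl]-2,6-dimethylnona-2,6-dienoate (present as its phenoxide) | C/C(=C\CC[C@]1(C)CCc2cc(O)cc(C)c2O1)CC/C=C(\C)C(=O)OC | intermediate (not isolated)
18 | (2E,6E)-9-[(2R)-6-hydroxy-2,8-dimethyl-3,4-dihydro-2H-chromen-2-yl]-2,6-dimethylnona-2,6-dienoic acid | C/C(=C\CC[C@]1(C)CCc2cc(O)cc(C)c2O1)CC/C=C(\C)C(=O)O | target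

Total steps: 11. Longest linear sequence: 8 steps (steps 1–5 and 9–11, from (R)-linalool); the arene branch is steps 6–8.

Steps most likely to fail

1. Step 10. C–O reductive elimination from the hindered, electron-rich arylpalladium alkoxide may be slow, so that hydrodebromination or catalyst decomposition outruns ring closure. Fallback: setting out from 15, the same O1–C8a bond is made by a copper-mediated Ullmann-type etherification (CuCl, 3,4,7,8-tetramethyl-1,10-phenanthroline, Cs2CO3, toluene, 110 °C). This runs through a copper alkoxide, not a palladium cross-coupling cycle, and likewise leaves the C2–O bond intact. It comes back to the route at 16 and makes no new compound (F0).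

2. Step 3. The tertiary lithium alkoxide may attack the allylic bromide intramolecularly (SN2′ closure to a vinyl tetrahydrofuran), or the bromide may be lost by elimination, before the enolate has displaced it. Fallback: setting out from 4, the weakly basic anion of ethyl (phenylsulfonyl)acetate (K2CO3, DMF, rt), which leaves the alcohol protonated, should give ethyl (4E,8R)-8-hydroxy-4,8-dimethyl-2-(phenylsulfonyl)deca-4,9-dienoate F1 as both C2 epimers. Reductive desulfonylation (SmI2, THF/EtOH, −78 to 0 °C) then comes back to the route at 5.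

3. Step 9. Excess borane may add to a trisubstituted alkene or reduce the enoate, the ester may hydrolyse under the aqueous base, and transmetalation next to the free alcohol may be slow. Fallback: the coupling is moved ahead of enoate formation. Setting out from 5 and 13, the same 9-BBN hydroboration and PdCl2(dppf) coupling should pass through ethyl (4E,8S)-10-(9-borabicyclo[3.3.1]nonan-9-yl)-8-hydroxy-4,8-dimethyldec-4-enoate F2 to give ethyl (4E,8R)-10-{2-bromo-3-methyl-5-[(triisopropylsilyl)oxy]phenyl}-8-hydroxy-4,8-dimethyldec-4-enoate F3. iBu2AlH at −78 °C should then give (4E,8R)-10-{2-bromo-3-methyl-5-[(triisopropylsilyl)oxy]phenyl}-8-hydroxy-4,8-dimethyldec-4-enal F4, and Wittig olefination with 7 comes back to the route at 15.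

Further compounds
F0 | step 10 | none | none
F1 | step 3 | ethyl (4E,8R)-8-hydroxy-4,8-dimethyl-2-(phenylsulfonyl)deca-4,9-dienoate | C=C[C@](C)(O)CC/C=C(\C)CC(C(=O)OCC)S(=O)(=O)c1ccccc1
F2 | step 9 | ethyl (4E,8S)-10-(9-borabicyclo[3.3.1]nonan-9-yl)-8-hydroxy-4,8-dimethyldec-4-enoate | CCOC(=O)CC/C(C)=C/CC[C@@](C)(O)CCB1C2CCCC1CCC2
F3 | step 9 | ethyl (4E,8R)-10-{2-bromo-3-methyl-5-[(triisopropylsilyl)oxy]phenyl}-8-hydroxy-4,8-dimethyldec-4-enoate | CCOC(=O)CC/C(C)=C/CC[C@@](C)(O)CCc1cc(O[Si](C(C)C)(C(C)C)C(C)C)cc(C)c1Br
F4 | step 9 | (4E,8R)-10-{2-bromo-3-methyl-5-[(triisopropylsilyl)oxy]phenyl}-8-hydroxy-4,8-dimethyldec-4-enal | O=CCC/C(C)=C/CC[C@@](C)(O)CCc1cc(O[Si](C(C)C)(C(C)C)C(C)C)cc(C)c1Br
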